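**Strategy.** The cyclopentenone is disconnected at C5–C6 (1-oxaspiro[4.4]nonane numbering). C6 is a tertiary α-hydroxy ester and its neighbour, spiro carbon C5, lies between the C4 and C9 ketones, so this bond is a latent aldol of a β-diketone enol onto an α-keto ester, both held cis on the C7=C8 bis(enol ether). The precursor is the flat, achiral enedione keto ester 14, a 2-acyl-3-hydroxyfuran unmasked from a 3,4-dimethoxyfuran (bifuran 12) by singlet oxygen. A chiral copper Lewis acid then closes the carbocycle in a Nazarov-like 4π event that creates both quaternary stereocentres at once, funnelling the racemic, tautomerising precursors into one isomer.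

Key step: step 8

Remark: in the numbering used (O1, C2 aryl, C3, C4 ketone, C5 spiro, C6 carbinol, C7 and C8 methoxy carbons, C9 ketone) the given SMILES corresponds to (5S,6R), with 6-OH and O1 on the same face of the carbocycle and the ester cis to C4.

**Step 1**
Reactants: 1 dimethyl 2,2'-oxydiacetate; 2 dimethyl oxalate
Product: 3 dimethyl 3,4-dihydroxyfuran-2,5-dicarboxylate
Conditions: NaOMe (2.2 equiv), MeOH, reflux; then aq HCl, 0 °C
Reagents that add atoms: none
Why: A double Claisen (Dieckmann-type) condensation of the two ester-activated methylene groups with the two oxalate carbonyls should give the furan, which is drawn from the equilibrium as its aromatic bis-enolate.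

**Step 2**
Reactants: 3 dimethyl 3,4-dihydroxyfuran-2,5-dicarboxylate
Product: 4 dimethyl 3,4-dimethoxyfuran-2,5-dicarboxylate
Conditions: MeI (2.5 equiv), K2CO3 (2.5 equiv), DMF, 40 °C
Reagents that add atoms: methyl iodide, CI
Why: Williamson O-methylation of the two acidic, ester-flanked enolic hydroxyl groups should proceed cleanly on oxygen.

**Step 3**
Reactants: 4 dimethyl 3,4-dimethoxyfuran-2,5-dicarboxylate
Product: 5 3,4-dimethoxy-5-(methoxycarbonyl)furan-2-carboxylic acid
Conditions: KOH (1.0 equiv), MeOH–THF, 0 → 23 °C; then aq HCl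
Reagents that add atoms: potassium hydroxide, [K+].[OH-]
Why: Mono-saponification of a symmetric diester should stop after one ester because the first carboxylate, through its charge and its donation into the ring, slows attack of hydroxide on the second.

**Step 4**
Reactants: 5 3,4-dimethoxy-5-(methoxycarbonyl)furan-2-carboxylic acid
Product: 6 methyl 5-bromo-3,4-dimethoxyfuran-2-carboxylate
Conditions: NBS (1.05 equiv), DMF, 0 → 23 °C
Reagents that add atoms: N-bromosuccinimide, O=C1CCC(=O)N1Br
Why: Bromodecarboxylation (Hunsdiecker-type ipso-substitution) should occur because the only position open to electrophilic attack on this electron-rich furan is the carboxyl-bearing α-carbon, which then loses CO2.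

**Step 5**
Reactants: 7 1-[4-(benzyloxy)phenyl]ethan-1-one; 8 methyl 2-[(tert-butyldimethylsilyl)oxy]acetate
Product: 11 5-[4-(benzyloxy)phenyl]furan-3(2H)-one, via silyloxy diketone 9 (not isolated), via hydroxy diketone 10 (not isolated)
Conditions: 7, LiHMDS (2.2 equiv), THF, −78 °C; then 8, −78 → 0 °C; then aq HCl (3 M), THF, 23 °C
Reagents that add atoms: none
Why: Claisen condensation of the ketone enolate with the glycolate ester followed by acid desilylation should give a 1-hydroxy-2,4-diketone, which cyclodehydrates (5-exo-trig addition of OH to the aryl ketone, loss of water) to the 3(2H)-furanone.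

**Step 6**
Reactants: 11 5-[4-(benzyloxy)phenyl]furan-3(2H)-one; 6 methyl 5-bromo-3,4-dimethoxyfuran-2-carboxylate
Product: 12 methyl 5-{5-[4-(benzyloxy)phenyl]-3-oxo-2,3-dihydrofuran-2-yl}-3,4-dimethoxyfuran-2-carboxylate (racemic)
Conditions: Pd(OAc)2 (5 mol %), XPhos (2-dicyclohexylphosphino-2',4',6'-triisopropylbiphenyl, 10 mol %), K3PO4 (2.5 equiv), toluene, 90 °C, argon; aq NH4Cl work-up under argon
Reagents that add atoms: none
Why: Palladium-catalysed α-arylation of a ketone enolate (here the aromatic 3-furanolate) with a heteroaryl bromide should form the C–C bond, the phosphate base sparing both esters, the flanking methoxy group blocking a second arylation, and the new stereocentre being formed racemic and labile, which is irrelevant because it is planarised in step 7.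

**Step 7**
Reactants: 12 methyl 5-{5-[4-(benzyloxy)phenyl]-3-oxo-2,3-dihydrofuran-2-yl}-3,4-dimethoxyfuran-2-carboxylate
Product: 14 methyl (3Z)-5-{5-[4-(benzyloxy)phenyl]-3-hydroxyfuran-2-yl}-3,4-dimethoxy-2,5-dioxopent-3-enoate, via endoperoxide 13 (not isolated)
Conditions: O2, visible light, tetraphenylporphyrin (1 mol %), CH2Cl2, −78 °C; then Me2S (3 equiv), −78 → 0 °C; concentrated cold and used at once
Reagents that add atoms: dioxygen (as singlet oxygen), O=O
Why: [4+2] cycloaddition of singlet oxygen to the electron-rich dimethoxyfuran and reduction of the O–O bond should unmask the cis-enedione with the Z geometry inherited from the ring, the vinylogous-ester ring and the benzyl ether being inert, and the new 1,3-diketone should settle as the hydrogen-bonded 2-acyl-3-hydroxyfuran.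

**Step 8**
Reactants: 14 methyl (3Z)-5-{5-[4-(benzyloxy)phenyl]-3-hydroxyfuran-2-yl}-3,4-dimethoxy-2,5-dioxopent-3-enoate
Product: 15 methyl (5S,6R)-2-[4-(benzyloxy)phenyl]-6-hydroxy-7,8-dimethoxy-4,9-dioxo-1-oxaspiro[4.4]nona-2,7-diene-6-carboxylate
Conditions: [Cu((R,R)-t-Bu-box)](OTf)2 (10 mol %; t-Bu-box = 2,2'-(propane-2,2-diyl)bis(4-tert-butyl-4,5-dihydrooxazole)), 4 Å molecular sieves, CH2Cl2, −40 → 0 °C
Reagents that add atoms: none
Why: The divalent copper complex binds the C6 keto ester of 14 as an O,O-chelate, so that the C6 carbonyl, the C7=C8 bond and the hydrogen-bonded enol spanning C4–C5–C9 behave as an oxygen-stabilised pentadienyl cation that closes between C5 and C6 by a conrotatory 4π (Nazarov-type) cyclisation, which in polar terms is the intramolecular aldol addition of the β-diketone enol to the α-keto ester followed by proton transfer. The closest known reaction types are aldol and ene additions of enols and enol silanes to pyruvate-type esters chelated to Cu(OTf)2–bis(oxazoline) complexes and Lewis-acid-catalysed asymmetric Nazarov cyclisations of chelating dienones. Only the carbocycle is closed, by 5-exo-trig attack on the C6 carbonyl (4π-conrotatory when counted along C5–C9–C8–C7–C6), the cis C7=C8 geometry inherited from the furan keeping the termini within reach. C6 is set by the ligand: in the square-planar chelate the tert-butyl groups of the (R,R)-ligand should cover the si face of the C6 carbonyl, as the enantiomeric ligand covers the re face of pyruvates, so C5 should add to the re face and give 6R. C5 is set relative to C6 by the geometry of the termini: the O–H···O=C9 hydrogen bond of the acylhydroxyfuran keeps O1 on the inside of the U-shaped array, the copper-bound C6 oxygen can only sit outside, and conrotation then places 6-OH cis to O1 and the ester cis to C4, which is 5S. The step needs C–C closure to outrun attack of the enol oxygen on C7 with loss of methanol and an unselective proton-catalysed closure, which two-point activation of the keto ester at low temperature without base should secure.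

**Step 9**
Reactants: 15 methyl (5S,6R)-2-[4-(benzyloxy)phenyl]-6-hydroxy-7,8-dimethoxy-4,9-dioxo-1-oxaspiro[4.4]nona-2,7-diene-6-carboxylate
Product: 16 target
Conditions: H2 (1 atm), Pd/C (10 wt %), EtOAc, 23 °C
Reagents that add atoms: none
Why: Catalytic hydrogenolysis of the benzyl aryl ether under neutral conditions should free the phenol without retro-aldol opening, the tetrasubstituted push–pull C7=C8 bond and the vinylogous-ester C2=C3 bond being poor hydrogenation substrates and both quaternary stereocentres untouched.

**Compound list**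

1 | dimethyl 2,2'-oxydiacetate (dimethyl diglycolate) | COC(=O)COCC(=O)OC | starting material
2 | dimethyl oxalate | COC(=O)C(=O)OC | starting material
3 | dimethyl 3,4-dihydroxyfuran-2,5-dicarboxylate | COC(=O)c1oc(C(=O)OC)c(O)c1O | intermediate
4 | dimethyl 3,4-dimethoxyfuran-2,5-dicarboxylate | COC(=O)c1oc(C(=O)OC)c(OC)c1OC | intermediate
5 | 3,4-dimethoxy-5-(methoxycarbonyl)furan-2-carboxylic acid | COC(=O)c1oc(C(=O)O)c(OC)c1OC | intermediate
6 | methyl 5-bromo-3,4-dimethoxyfuran-2-carboxylate | COC(=O)c1oc(Br)c(OC)c1OC | intermediate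
7 | 1-[4-(benzyloxy)phenyl]ethan-1-one | CC(=O)c1ccc(OCc2ccccc2)cc1 | starting material
8 | methyl 2-[(tert-butyldimethylsilyl)oxy]acetate | COC(=O)CO[Si](C)(C)C(C)(C)C | starting material
9 | 1-[4-(benzyloxy)phenyl]-4-[(tert-butyldimethylsilyl)oxy]butane-1,3-dione (not isolated) | O=C(CC(=O)CO[Si](C)(C)C(C)(C)C)c1ccc(OCc2ccccc2)cc1 | intermediate
10 | 1-[4-(benzyloxy)phenyl]-4-hydroxybutane-1,3-dione (not isolated) | O=C(CC(=O)CO)c1ccc(OCc2ccccc2)cc1 | intermediate
11 | 5-[4-(benzyloxy)phenyl]furan-3(2H)-one | O=C1COC(c2ccc(OCc3ccccc3)cc2)=C1 | intermediate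
12 | methyl 5-{5-[4-(benzyloxy)phenyl]-3-oxo-2,3-dihydrofuran-2-yl}-3,4-dimethoxyfuran-2-carboxylate (racemic, labile at C2 of the furanone) | COC(=O)c1oc(C2OC(c3ccc(OCc4ccccc4)cc3)=CC2=O)c(OC)c1OC | intermediate
13 | methyl 4-{5-[4-(benzyloxy)phenyl]-3-oxo-2,3-dihydrofuran-2-yl}-5,6-dimethoxy-2,3,7-trioxabicyclo[2.2.1]hept-5-ene-1-carboxylate (endoperoxide, not isolated) | COC(=O)C12OOC(C3OC(c4ccc(OCc5ccccc5)cc4)=CC3=O)(O1)C(OC)=C2OC | intermediate
14 | methyl (3Z)-5-{5-[4-(benzyloxy)phenyl]-3-hydroxyfuran-2-yl}-3,4-dimethoxy-2,5-dioxopent-3-enoate | COC(=O)C(=O)/C(OC)=C(OC)\C(=O)c1oc(-c2ccc(OCc3ccccc3)cc2)cc1O | intermediate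
15 | methyl (5S,6R)-2-[4-(benzyloxy)phenyl]-6-hydroxy-7,8-dimethoxy-4,9-dioxo-1-oxaspiro[4.4]nona-2,7-diene-6-carboxylate | COC(=O)[C@@]1(O)C(OC)=C(OC)C(=O)[C@]12OC(c1ccc(OCc3ccccc3)cc1)=CC2=O | intermediate
16 | methyl (5S,6R)-6-hydroxy-2-(4-hydroxyphenyl)-7,8-dimethoxy-4,9-dioxo-1-oxaspiro[4.4]nona-2,7-diene-6-carboxylate | COC(=O)[C@@]1(O)C(OC)=C(OC)C(=O)[C@]12OC(c1ccc(O)cc1)=CC2=O | target

**Step count and risks**

Total steps: 9. Longest linear sequence: 8 steps (steps 1–4 and 6–9); step 5 is a one-step side branch.

Steps most likely to fail: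

1. Step 8. The β-diketone enol may displace triflate from copper, so that closure runs through an unselective proton-catalysed path and facial selectivity is lost. The enol oxygen may add to C7 with loss of methanol. The closure may be reversible (retro-aldol) and erode selectivity. The termini may react from the other rotamer and give the C5 epimer. Fallback: from 14, the enol would be silylated (TESOTf, 2,6-lutidine, CH2Cl2, −78 °C) to the triethylsilyl enol ether F1, which can neither chelate copper nor attack through oxygen. A Mukaiyama aldol cyclisation under [Cu((R,R)-t-Bu-box)](SbF6)2 (10 mol %, CH2Cl2, −78 → −40 °C), in which the silyl group passes to the new C6 alkoxide and makes the closure irreversible, should give the 6-O-triethylsilyl ether F2. HF·pyridine in THF at 0 °C would then return the route at 15.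

2. Step 6. Oxidative addition or reductive elimination may be slow at the hindered, electron-rich bromofuran; the furanolate may undergo O-arylation or double arylation; the product enolate may autoxidise at C2. Fallback: the furanone ring would be built onto the dimethoxyfuran instead of being coupled to it. From 5, catalytic protodecarboxylation (Ag2CO3 10 mol %, AcOH 5 mol %, DMSO, 120 °C) should give methyl 3,4-dimethoxyfuran-2-carboxylate F3. Friedel–Crafts hydroxyalkylation at its free α-position with methyl glyoxylate (COC(=O)C=O; Sc(OTf)3 10 mol %, CH2Cl2, 0 °C) should give the furylglycolate F4, and TBSCl with imidazole in DMF the silyl ether F5. Claisen condensation of F5 with the lithium enolate of 7 (LiHMDS, THF, −78 → 0 °C) should give the silyloxy diketone F6, which aq HCl in THF would desilylate to the hydroxy diketone F7 and cyclodehydrate in the same flask, returning the route at 12.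

3. Step 7. Photooxygenation may occur at the enol tautomer of 12 (C2 of the furanone) instead of at the dimethoxyfuran; the endoperoxide may fragment before it is reduced; 14 may cyclise unselectively during isolation. Fallback: a Clauson-Kaas-type two-stage unmasking. From 12, bromine in methanol buffered with KOAc at −40 °C (or anodic oxidation in methanol) should give the storable 2,5-dimethoxy-2,5-dihydrofuran F8 as a mixture of diastereomers. Hydrolysis of its two ketals with pyridinium p-toluenesulfonate in wet acetone at 0 °C just before the key step would return the route at 14.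

**Further compounds**

F1 | step 8 | methyl (3Z)-5-{5-[4-(benzyloxy)phenyl]-3-[(triethylsilyl)oxy]furan-2-yl}-3,4-dimethoxy-2,5-dioxopent-3-enoate | COC(=O)C(=O)/C(OC)=C(OC)\C(=O)c1oc(-c2ccc(OCc3ccccc3)cc2)cc1O[Si](CC)(CC)CC
F2 | step 8 | methyl (5S,6R)-2-[4-(benzyloxy)phenyl]-7,8-dimethoxy-4,9-dioxo-6-[(triethylsilyl)oxy]-1-oxaspiro[4.4]nona-2,7-diene-6-carboxylate | COC(=O)[C@@]1(O[Si](CC)(CC)CC)C(OC)=C(OC)C(=O)[C@]12OC(c1ccc(OCc3ccccc3)cc1)=CC2=O
F3 | step 6 | methyl 3,4-dimethoxyfuran-2-carboxylate | COC(=O)c1occ(OC)c1OC
F4 | step 6 | methyl 5-(1-hydroxy-2-methoxy-2-oxoethyl)-3,4-dimethoxyfuran-2-carboxylate (racemic) | COC(=O)C(O)c1oc(C(=O)OC)c(OC)c1OC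
F5 | step 6 | methyl 5-{1-[(tert-butyldimethylsilyl)oxy]-2-methoxy-2-oxoethyl}-3,4-dimethoxyfuran-2-carboxylate (racemic) | COC(=O)C(O[Si](C)(C)C(C)(C)C)c1oc(C(=O)OC)c(OC)c1OC
F6 | step 6 | methyl 5-{4-[4-(benzyloxy)phenyl]-1-[(tert-butyldimethylsilyl)oxy]-2,4-dioxobutyl}-3,4-dimethoxyfuran-2-carboxylate (not isolated) | COC(=O)c1oc(C(O[Si](C)(C)C(C)(C)C)C(=O)CC(=O)c2ccc(OCc3ccccc3)cc2)c(OC)c1OC
F7 | step 6 | methyl 5-{4-[4-(benzyloxy)phenyl]-1-hydroxy-2,4-dioxobutyl}-3,4-dimethoxyfuran-2-carboxylate (not isolated) | COC(=O)c1oc(C(O)C(=O)CC(=O)c2ccc(OCc3ccccc3)cc2)c(OC)c1OC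
F8 | step 7 | methyl 5-{5-[4-(benzyloxy)phenyl]-3-oxo-2,3-dihydrofuran-2-yl}-2,3,4,5-tetramethoxy-2,5-dihydrofuran-2-carboxylate (mixture of diastereomers) | COC(=O)C1(OC)OC(OC)(C2OC(c3ccc(OCc4ccccc4)cc3)=CC2=O)C(OC)=C1OC
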